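**Strategy.** Labdane numbering is used: C9 carries the side chain, C10 the angular methyl, C8 the hydroxyl and the formyl group (C17). Ring B is read as the cyclohexene of an intramolecular Diels–Alder reaction: its C5–C10 and C8–C9 bonds join the acetoxydiene C5=C6–C7=C8 to the geranial-type enal C9=C10, and the C1–C4 tether becomes ring A. One operation closes both rings and sets C5, C8, C9 and C10 through alkene geometry and an endo transition state, steered by the C3 silyl ether. The precursor is an acyclic trienal assembled from geranyl acetate, a prenylborane and an (E)-iodoenol acetate; the side chain follows by B-alkyl Suzuki coupling.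

Key step: step 8

Assumption: the B-prenyl borane made from (+)-α-pinene attacks the Si face of the aldehyde, as the parent B-allyl reagent does.
Remark: the target is read as the 13Z acid with the 8-hydroxyl axial and cis to the C10 methyl; compounds 12–21 all have the 3R,5S,8R,9S,10R configuration in labdane numbering.

Step 1
Reactants: 1 geranyl acetate, (2E)-3,7-dimethylocta-2,6-dien-1-yl acetate
Product: 3 (2E)-3-methyl-6-oxohex-2-en-1-yl acetate, via secondary ozonide 2 (not isolated)
Conditions: O3 (1.0 equiv, dye end-point), CH2Cl2, −78 °C; then Me2S, −78 °C → rt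
Reagents that add atoms: ozone, [O-][O+]=O
Why: Criegee ozonolysis is chemoselective for the electron-rich 6,7-trisubstituted alkene over the 2,3-alkene that the allylic acetate deactivates, and reductive work-up of the ozonide gives the aldehyde; no stereocentre is formed.

Step 2
Reactants: 3 (2E)-3-methyl-6-oxohex-2-en-1-yl acetate
Product: 5 (2E,6R)-6-hydroxy-3,7,7-trimethylnona-2,8-dien-1-yl acetate, via borinate ester 4 (not isolated)
Conditions: (−)-Ipc2BH (from (+)-α-pinene), 3-methylbuta-1,2-diene, THF, −25 → 0 °C; then 3, Et2O, −78 °C; then NaBO3·4H2O, THF/H2O, rt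
Reagents that add atoms: (−)-B-(3-methylbut-2-en-1-yl)diisopinocampheylborane, CC(C)=CCB([C@@H]1C[C@@H]2C[C@H]([C@H]1C)C2(C)C)[C@@H]1C[C@@H]2C[C@H]([C@H]1C)C2(C)C, made in the flask from (−)-Ipc2BH and 3-methylbuta-1,2-diene, CC(C)=C=C
Why: Asymmetric allylboration (reverse prenylation): the allylborane adds through its γ-carbon in a closed chair transition state, building the quaternary carbon (future C4), and the isopinocampheyl groups direct it to the Si face of the aldehyde, which sets the R carbinol centre (future C3).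

Step 3
Reactants: 5 (2E,6R)-6-hydroxy-3,7,7-trimethylnona-2,8-dien-1-yl acetate
Product: 6 (2E,6R)-6-[(tert-butyldimethylsilyl)oxy]-3,7,7-trimethylnona-2,8-dien-1-yl acetate
Conditions: TBSOTf, 2,6-lutidine, CH2Cl2, −78 → 0 °C
Reagents that add atoms: tert-butyldimethylsilyl triflate, CC(C)(C)[Si](C)(C)OS(=O)(=O)C(F)(F)F
Why: Silylation with the silyl triflate is strong enough for the hindered secondary alcohol beside the quaternary carbon and leaves the configuration untouched.

Step 4
Reactants: 6 (2E,6R)-6-[(tert-butyldimethylsilyl)oxy]-3,7,7-trimethylnona-2,8-dien-1-yl acetate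
Product: 7 (2E,6R)-6-[(tert-butyldimethylsilyl)oxy]-3,7,7-trimethylnona-2,8-dien-1-ol
Conditions: K2CO3 (cat.), MeOH, 0 °C → rt
Reagents that add atoms: none
Why: Base-catalysed transesterification (methanolysis) removes the primary allylic acetate and leaves the silyl ether alone.

Step 5
Reactants: 8 prop-2-yn-1-yl acetate (propargyl acetate)
Product: 9 (1E)-1-iodoprop-1-ene-2,3-diyl diacetate
Conditions: PhI(OAc)2 (0.55 equiv), I2 (0.55 equiv), CH2Cl2, rt, dark
Reagents that add atoms: (diacetoxyiodo)benzene, CC(=O)OI(OC(C)=O)c1ccccc1; iodine, II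
Why: Iodoacetoxylation: acetyl hypoiodite formed in the flask adds across the terminal alkyne through an iodonium ion that acetate opens anti at the internal carbon (Markovnikov), which should give the E isomer with iodine trans to the acetoxy group.

Step 6
Reactants: 7 (2E,6R)-6-[(tert-butyldimethylsilyl)oxy]-3,7,7-trimethylnona-2,8-dien-1-ol; 9 (1E)-1-iodoprop-1-ene-2,3-diyl diacetate
Product: 10 (2E,4E,7R,10E)-7-[(tert-butyldimethylsilyl)oxy]-12-hydroxy-6,6,10-trimethyldodeca-2,4,10-triene-1,2-diyl diacetate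
Conditions: Pd(OAc)2 (10 mol%), Bu4NCl, NaHCO3, DMF, 45 °C
Reagents that add atoms: none
Why: Mizoroki–Heck reaction under ligand-free phase-transfer conditions: the alkenylpalladium species adds to the unsubstituted terminus of the vinyl group, syn β-hydride elimination can only give the conjugated E alkene because C4 is quaternary, and the geometry of the iodoalkene is retained.

Step 7
Reactants: 10 (2E,4E,7R,10E)-7-[(tert-butyldimethylsilyl)oxy]-12-hydroxy-6,6,10-trimethyldodeca-2,4,10-triene-1,2-diyl diacetate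
Product: 11 (2E,4E,7R,10E)-7-[(tert-butyldimethylsilyl)oxy]-6,6,10-trimethyl-12-oxododeca-2,4,10-triene-1,2-diyl diacetate
Conditions: MnO2 (activated, excess), CH2Cl2, rt
Reagents that add atoms: none
Why: Heterogeneous MnO2 oxidation is selective for the allylic alcohol and keeps the E geometry of the enal and of the enol acetate.

Step 8
Reactants: 11 (2E,4E,7R,10E)-7-[(tert-butyldimethylsilyl)oxy]-6,6,10-trimethyl-12-oxododeca-2,4,10-triene-1,2-diyl diacetate
Product: 12 [(1S,2R,4aS,6R,8aR)-2-acetoxy-6-[(tert-butyldimethylsilyl)oxy]-1-formyl-5,5,8a-trimethyl-1,2,4a,5,6,7,8,8a-octahydronaphthalen-2-yl]methyl acetate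
Conditions: Me2AlCl (promoter, 2.5 equiv), CH2Cl2, −78 → −20 °C
Reagents that add atoms: none
Why: Me2AlCl binds the formyl oxygen and lowers the LUMO of the enal, so that the acetoxydiene adds in an asynchronous concerted [4+2] in which the C5–C10 bond (nucleophilic diene terminus to the enal β-carbon) runs ahead of the C8–C9 bond; the closest known reaction type is the Lewis acid-promoted type 1 intramolecular Diels–Alder reaction of 2,8,10-undecatrienals, which gives trans-fused octalins through the endo transition state. Ring A closes as the six-membered ring of the four-carbon tether (chair, C5–C10 bond, exo with respect to the C9=C10 bond), and ring B is the new cyclohexene, closed suprafacially on both components. C9 and C10 follow from the E geometry of the enal (formyl group and C10 methyl cis); the trans ring fusion at C5/C10 follows from the endo position of the aluminium-bound formyl group with the tether anti; C8 follows from the 7E enol acetate, whose acetoxy group is outside and whose acetoxymethyl group is inside, so that the acetoxy group ends cis to the C9 formyl group and the C10 methyl. The absolute sense comes from C3: its silyloxy group sits equatorial in the chair-like tether next to the gem-dimethyl group and so selects one diene face. The step needs endo over exo selectivity and this facial selectivity; the Lewis acid secures the first, the C3 stereocentre the second, and the tether fixes the regiochemistry.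

Step 9
Reactants: 12 [(1S,2R,4aS,6R,8aR)-2-acetoxy-6-[(tert-butyldimethylsilyl)oxy]-1-formyl-5,5,8a-trimethyl-1,2,4a,5,6,7,8,8a-octahydronaphthalen-2-yl]methyl acetate
Product: 13 [(1S,2R,4aS,6R,8aR)-2-acetoxy-6-[(tert-butyldimethylsilyl)oxy]-1-formyl-5,5,8a-trimethyldecahydronaphthalen-2-yl]methyl acetate
Conditions: H2 (1 atm), 5% Rh/Al2O3, EtOAc, rt
Reagents that add atoms: none
Why: Catalytic hydrogenation of the cis-disubstituted ring alkene; rhodium on alumina is chosen because it is far less prone than palladium to hydrogenolysis of the allylic tertiary acetate and leaves the hindered aldehyde, and no stereocentre is formed.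

Step 10
Reactants: 13 [(1S,2R,4aS,6R,8aR)-2-acetoxy-6-[(tert-butyldimethylsilyl)oxy]-1-formyl-5,5,8a-trimethyldecahydronaphthalen-2-yl]methyl acetate
Product: 14 [(1S,2R,4aS,6R,8aR)-2-acetoxy-6-[(tert-butyldimethylsilyl)oxy]-1-ethenyl-5,5,8a-trimethyldecahydronaphthalen-2-yl]methyl acetate
Conditions: Zn, CH2Br2, TiCl4, THF/CH2Cl2, 0 °C → rt
Reagents that add atoms: dibromomethane, BrCBr
Why: Takai–Lombardo methylenation: the non-basic zinc–titanium methylene reagent converts hindered, enolisable aldehydes without epimerisation at C9 or elimination of the β-acetoxy group and does not touch the esters.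

Step 11
Reactants: 15 ethyl but-2-ynoate
Product: 16 ethyl (2Z)-3-iodobut-2-enoate
Conditions: NaI, AcOH, 115 °C
Reagents that add atoms: sodium iodide, [Na+].[I-]
Why: Hydroiodination of the ynoate: conjugate addition of iodide and anti protonation give the Z iodoalkene (iodine cis to the ester) under kinetic control.

Step 12
Reactants: 14 [(1S,2R,4aS,6R,8aR)-2-acetoxy-6-[(tert-butyldimethylsilyl)oxy]-1-ethenyl-5,5,8a-trimethyldecahydronaphthalen-2-yl]methyl acetate; 16 ethyl (2Z)-3-iodobut-2-enoate
Product: 18 ethyl (2Z)-5-[(1S,2R,4aS,6R,8aR)-2-acetoxy-2-(acetoxymethyl)-6-[(tert-butyldimethylsilyl)oxy]-5,5,8a-trimethyldecahydronaphthalen-1-yl]-3-methylpent-2-enoate, via trialkylborane 17 (not isolated)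
Conditions: 9-BBN dimer, THF, 0 → 50 °C; then 16, Pd(dppf)Cl2 (5 mol%), AsPh3, K3PO4 (3 M aq), DMF, rt
Reagents that add atoms: 9-borabicyclo[3.3.1]nonane, B1C2CCCC1CCC2 (its atoms stay in 17 only; 18 takes nothing but hydrogen from it)
Why: Anti-Markovnikov hydroboration of the monosubstituted alkene with 9-BBN followed by B-alkyl Suzuki–Miyaura coupling, in which the alkenyl iodide couples with retention and so delivers the 13Z trisubstituted enoate.

Step 13
Reactants: 18 ethyl (2Z)-5-[(1S,2R,4aS,6R,8aR)-2-acetoxy-2-(acetoxymethyl)-6-[(tert-butyldimethylsilyl)oxy]-5,5,8a-trimethyldecahydronaphthalen-1-yl]-3-methylpent-2-enoate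
Product: 19 (2Z)-5-[(1S,2R,4aS,6R,8aR)-6-[(tert-butyldimethylsilyl)oxy]-2-hydroxy-2-(hydroxymethyl)-5,5,8a-trimethyldecahydronaphthalen-1-yl]-3-methylpent-2-enoic acid
Conditions: LiOH·H2O, THF/MeOH/H2O, 45 °C; then aq HCl to pH 4
Reagents that add atoms: water (as hydroxide), O
Why: Saponification cleaves the ethyl ester and the primary acetate, and the tertiary acetate follows after 1,2-acyl shift to the freed primary hydroxyl, while the hindered silyl ether and the Z alkene should survive.

Step 14
Reactants: 19 (2Z)-5-[(1S,2R,4aS,6R,8aR)-6-[(tert-butyldimethylsilyl)oxy]-2-hydroxy-2-(hydroxymethyl)-5,5,8a-trimethyldecahydronaphthalen-1-yl]-3-methylpent-2-enoic acid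
Product: 20 (2Z)-5-[(1S,2R,4aS,6R,8aR)-6-[(tert-butyldimethylsilyl)oxy]-2-formyl-2-hydroxy-5,5,8a-trimethyldecahydronaphthalen-1-yl]-3-methylpent-2-enoic acid
Conditions: IBX, DMSO/THF, rt
Reagents that add atoms: none
Why: IBX oxidises the primary alcohol to the aldehyde, cannot oxidise the tertiary alcohol, does not cleave 1,2-diols and tolerates the free acid, and C8 carries no hydrogen and cannot epimerise.

Step 15
Reactants: 20 (2Z)-5-[(1S,2R,4aS,6R,8aR)-6-[(tert-butyldimethylsilyl)oxy]-2-formyl-2-hydroxy-5,5,8a-trimethyldecahydronaphthalen-1-yl]-3-methylpent-2-enoic acid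
Product: 21 (2Z)-5-[(1S,2R,4aS,6R,8aR)-2-formyl-2,6-dihydroxy-5,5,8a-trimethyldecahydronaphthalen-1-yl]-3-methylpent-2-enoic acid (CNP0273710.1)
Conditions: HF (48% aq), MeCN, 0 °C → rt
Reagents that add atoms: none
Why: Acidic fluoride desilylation removes the hindered secondary silyl ether under conditions mild enough for the tertiary α-hydroxy aldehyde and the Z enoic acid.

**Compound list**

1 | geranyl acetate, (2E)-3,7-dimethylocta-2,6-dien-1-yl acetate | CC(=O)OC/C=C(\C)CCC=C(C)C | starting material
2 | secondary ozonide, (2E)-5-(5,5-dimethyl-1,2,4-trioxolan-3-yl)-3-methylpent-2-en-1-yl acetate | CC(=O)OC/C=C(\C)CCC1OOC(C)(C)O1 | intermediate (not isolated)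
3 | (2E)-3-methyl-6-oxohex-2-en-1-yl acetate | CC(=O)OC/C=C(\C)CCC=O | intermediate
4 | bis(isopinocampheyl)borinate ester of 5 | CC(=O)OC/C=C(\C)CC[C@@H](OB([C@@H]1C[C@@H]2C[C@H]([C@H]1C)C2(C)C)[C@@H]1C[C@@H]2C[C@H]([C@H]1C)C2(C)C)C(C)(C)C=C | intermediate (not isolated)
5 | (2E,6R)-6-hydroxy-3,7,7-trimethylnona-2,8-dien-1-yl acetate | CC(=O)OC/C=C(\C)CC[C@@H](O)C(C)(C)C=C | intermediate
6 | (2E,6R)-6-[(tert-butyldimethylsilyl)oxy]-3,7,7-trimethylnona-2,8-dien-1-yl acetate | CC(=O)OC/C=C(\C)CC[C@@H](O[Si](C)(C)C(C)(C)C)C(C)(C)C=C | intermediate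
7 | (2E,6R)-6-[(tert-butyldimethylsilyl)oxy]-3,7,7-trimethylnona-2,8-dien-1-ol | OC/C=C(\C)CC[C@@H](O[Si](C)(C)C(C)(C)C)C(C)(C)C=C | intermediate
8 | prop-2-yn-1-yl acetate | C#CCOC(C)=O | starting material
9 | (1E)-1-iodoprop-1-ene-2,3-diyl diacetate | I/C=C(\COC(C)=O)OC(C)=O | intermediate
10 | (2E,4E,7R,10E)-7-[(tert-butyldimethylsilyl)oxy]-12-hydroxy-6,6,10-trimethyldodeca-2,4,10-triene-1,2-diyl diacetate | OC/C=C(\C)CC[C@@H](O[Si](C)(C)C(C)(C)C)C(C)(C)/C=C/C=C(\COC(C)=O)OC(C)=O | intermediate
11 | (2E,4E,7R,10E)-7-[(tert-butyldimethylsilyl)oxy]-6,6,10-trimethyl-12-oxododeca-2,4,10-triene-1,2-diyl diacetate | O=C/C=C(\C)CC[C@@H](O[Si](C)(C)C(C)(C)C)C(C)(C)/C=C/C=C(\COC(C)=O)OC(C)=O | intermediate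
12 | [(1S,2R,4aS,6R,8aR)-2-acetoxy-6-[(tert-butyldimethylsilyl)oxy]-1-formyl-5,5,8a-trimethyl-1,2,4a,5,6,7,8,8a-octahydronaphthalen-2-yl]methyl acetate | O=C[C@H]1[C@]2(C)CC[C@@H](O[Si](C)(C)C(C)(C)C)C(C)(C)[C@H]2C=C[C@]1(OC(C)=O)COC(C)=O | intermediate
13 | [(1S,2R,4aS,6R,8aR)-2-acetoxy-6-[(tert-butyldimethylsilyl)oxy]-1-formyl-5,5,8a-trimethyldecahydronaphthalen-2-yl]methyl acetate | O=C[C@H]1[C@]2(C)CC[C@@H](O[Si](C)(C)C(C)(C)C)C(C)(C)[C@H]2CC[C@]1(OC(C)=O)COC(C)=O | intermediate
14 | [(1S,2R,4aS,6R,8aR)-2-acetoxy-6-[(tert-butyldimethylsilyl)oxy]-1-ethenyl-5,5,8a-trimethyldecahydronaphthalen-2-yl]methyl acetate | C=C[C@H]1[C@]2(C)CC[C@@H](O[Si](C)(C)C(C)(C)C)C(C)(C)[C@H]2CC[C@]1(OC(C)=O)COC(C)=O | intermediate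
15 | ethyl but-2-ynoate | CC#CC(=O)OCC | starting material
16 | ethyl (2Z)-3-iodobut-2-enoate | C/C(I)=C/C(=O)OCC | intermediate
17 | 9-{2-[(1S,2R,4aS,6R,8aR)-2-acetoxy-2-(acetoxymethyl)-6-[(tert-butyldimethylsilyl)oxy]-5,5,8a-trimethyldecahydronaphthalen-1-yl]ethyl}-9-borabicyclo[3.3.1]nonane | C1CCC2CCCC1B2CC[C@H]1[C@]2(C)CC[C@@H](O[Si](C)(C)C(C)(C)C)C(C)(C)[C@H]2CC[C@]1(OC(C)=O)COC(C)=O | intermediate (not isolated)
18 | ethyl (2Z)-5-[(1S,2R,4aS,6R,8aR)-2-acetoxy-2-(acetoxymethyl)-6-[(tert-butyldimethylsilyl)oxy]-5,5,8a-trimethyldecahydronaphthalen-1-yl]-3-methylpent-2-enoate | C/C(=C/C(=O)OCC)CC[C@H]1[C@]2(C)CC[C@@H](O[Si](C)(C)C(C)(C)C)C(C)(C)[C@H]2CC[C@]1(OC(C)=O)COC(C)=O | intermediate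
19 | (2Z)-5-[(1S,2R,4aS,6R,8aR)-6-[(tert-butyldimethylsilyl)oxy]-2-hydroxy-2-(hydroxymethyl)-5,5,8a-trimethyldecahydronaphthalen-1-yl]-3-methylpent-2-enoic acid | C/C(=C/C(=O)O)CC[C@H]1[C@]2(C)CC[C@@H](O[Si](C)(C)C(C)(C)C)C(C)(C)[C@H]2CC[C@]1(O)CO | intermediate
20 | (2Z)-5-[(1S,2R,4aS,6R,8aR)-6-[(tert-butyldimethylsilyl)oxy]-2-formyl-2-hydroxy-5,5,8a-trimethyldecahydronaphthalen-1-yl]-3-methylpent-2-enoic acid | C/C(=C/C(=O)O)CC[C@H]1[C@]2(C)CC[C@@H](O[Si](C)(C)C(C)(C)C)C(C)(C)[C@H]2CC[C@]1(O)C=O | intermediate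
21 | (2Z)-5-[(1S,2R,4aS,6R,8aR)-2-formyl-2,6-dihydroxy-5,5,8a-trimethyldecahydronaphthalen-1-yl]-3-methylpent-2-enoic acid | C/C(=C/C(=O)O)CC[C@H]1[C@]2(C)CC[C@@H](O)C(C)(C)[C@H]2CC[C@]1(O)C=O | target

**Step count.** Total: 15 steps. Longest linear sequence: 13 steps (steps 1–4, 6–10, 12–15, from geranyl acetate).

**Steps most likely to fail**

1. Step 8 (key step). The cycloaddition may be slower than side reactions, because the acetoxymethyl group stands cis (inside) on the diene terminus and disfavours the s-cis conformer, and both new bonds join congested carbons. Ionisation or elimination of the allylic and enol acetates by the Lewis acid, E/Z isomerisation of the aluminium-bound enal, or closure through the exo transition state to a cis-fused decalin could then compete. Fallback: a cationic Diels–Alder reaction of the acetal, whose 2-alkoxyallyl cation is a far stronger dienophile than the neutral Lewis acid complex. It sets out from 11. Treatment with 1,2-bis(trimethylsilyloxy)ethane and catalytic TMSOTf in CH2Cl2 at −78 °C should give the trienal dioxolane F1. Warming this in the same flask to −40 °C should ionise the acetal and close both rings to the cycloadduct dioxolane F2. PPTS in wet acetone at 40 °C should then release the aldehyde, and the route is rejoined at 12.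

2. Step 6. Carbopalladation of the neopentyl-type vinyl group may be slow, so that homocoupling of 9, base cleavage of its enol acetate or ionisation of its allylic acetate by zerovalent palladium takes over. Fallback: metathesis followed by Suzuki–Miyaura coupling in place of the Heck reaction. It sets out from 7. Cross-metathesis with vinylboronic acid pinacol ester (second-generation Hoveyda–Grubbs catalyst, CH2Cl2, 40 °C) should give the (E)-alkenylboronate F3. Coupling of this with 9 (Pd(dppf)Cl2, CsF, THF, rt), with retention at both alkenes, should give the diene, and the route is rejoined at 10.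

3. Step 10. The hindered aldehyde may enolise with trans-diaxial loss of acetic acid across C8–C9, or the neopentyl-type formyl group may not react at all. Fallback: a two-stage Peterson olefination. It sets out from 13. Addition of Me3SiCH2MgCl with CeCl3 (THF, −78 °C), a weakly basic organocerium reagent, should give the β-hydroxysilane F4 as a mixture of carbinol epimers. Acid-promoted anti elimination (BF3·OEt2, CH2Cl2, −20 °C) should convert both epimers to the alkene, and the route is rejoined at 14.

**Further compounds**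

F1 | step 8 | trienal dioxolane, (2E,4E,7R,10E)-7-[(tert-butyldimethylsilyl)oxy]-11-(1,3-dioxolan-2-yl)-6,6,10-trimethylundeca-2,4,10-triene-1,2-diyl diacetate | C1COC(O1)/C=C(\C)CC[C@@H](O[Si](C)(C)C(C)(C)C)C(C)(C)/C=C/C=C(\COC(C)=O)OC(C)=O
F2 | step 8 | cycloadduct dioxolane, [(1S,2R,4aS,6R,8aR)-2-acetoxy-6-[(tert-butyldimethylsilyl)oxy]-1-(1,3-dioxolan-2-yl)-5,5,8a-trimethyl-1,2,4a,5,6,7,8,8a-octahydronaphthalen-2-yl]methyl acetate | C1COC(O1)[C@H]1[C@]2(C)CC[C@@H](O[Si](C)(C)C(C)(C)C)C(C)(C)[C@H]2C=C[C@]1(OC(C)=O)COC(C)=O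
F3 | step 6 | (E)-alkenylboronate, (2E,6R,8E)-6-[(tert-butyldimethylsilyl)oxy]-3,7,7-trimethyl-9-(4,4,5,5-tetramethyl-1,3,2-dioxaborolan-2-yl)nona-2,8-dien-1-ol | OC/C=C(\C)CC[C@@H](O[Si](C)(C)C(C)(C)C)C(C)(C)/C=C/B1OC(C)(C)C(C)(C)O1
F4 | step 10 | β-hydroxysilane, [(1R,2R,4aS,6R,8aR)-2-acetoxy-6-[(tert-butyldimethylsilyl)oxy]-1-[1-hydroxy-2-(trimethylsilyl)ethyl]-5,5,8a-trimethyldecahydronaphthalen-2-yl]methyl acetate (both carbinol epimers) | C[Si](C)(C)CC(O)[C@H]1[C@]2(C)CC[C@@H](O[Si](C)(C)C(C)(C)C)C(C)(C)[C@H]2CC[C@]1(OC(C)=O)COC(C)=O
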